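**Strategy.** Ring C is cut at C4–C4a and O1–C2, which gives a ring A phenol and a ring B aryl vinyl ketone. The key step exploits that C4a lies ortho to the O1 hydroxyl, next to the C5 oxygen and para to the C7 methoxy (a phloroglucinol-type carbon nucleophile), and that C2 is stabilised as an oxocarbenium ion by O1 and the electron-rich ring B. In one pot a chiral phosphoric acid joins phenol 9 and enone 15 by Friedel–Crafts conjugate addition and hemiketalisation, and a Hantzsch ester reduces the cyclic oxocarbenium ion on one face: both bonds and the (S) centre at C2 form together. The precursor pair is a silylated prenylphenol and a silylated enone.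

Key step: step 8

Remark: flavan numbering is used (ring A: C4a to C8a; ring B: the 2,4-dioxygenated aryl group; ring C: O1, C2, C3, C4); the sense of induction of the acid in step 8 is assumed by analogy with ion-pair transfer hydrogenations, and the (S)-acid would be taken if a first run showed the opposite sense.

**Step 1**
Reactants: 1 5-methoxybenzene-1,3-diol (5-methoxyresorcinol); 2 triisopropylsilyl chloride
Product: 3 3-methoxy-5-[(triisopropylsilyl)oxy]phenol
Conditions: TIPSCl (1.0 equiv), imidazole, DMF, 0 °C
Reagents that add atoms: triisopropylsilyl chloride 2, CC(C)[Si](Cl)(C(C)C)C(C)C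
Why: Statistical monosilylation (silyl ether formation) of a twofold-symmetric diol, in which the bulky silyl group slows the second silylation and later shields its two neighbouring ring carbons.

**Step 2**
Reactants: 3 3-methoxy-5-[(triisopropylsilyl)oxy]phenol; 4 chloromethyl methyl ether
Product: 5 triisopropyl[3-methoxy-5-(methoxymethoxy)phenoxy]silane
Conditions: MOMCl, i-Pr2NEt, CH2Cl2, 0 °C to rt
Reagents that add atoms: chloromethyl methyl ether 4, COCCl
Why: O-alkylation of the phenol (methoxymethyl ether formation) places a strong ortho-metalation directing group on the oxygen that becomes O1.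

**Step 3**
Reactants: 5 triisopropyl[3-methoxy-5-(methoxymethoxy)phenoxy]silane; 6 1-bromo-3-methylbut-2-ene (prenyl bromide)
Product: 8 triisopropyl[3-methoxy-5-(methoxymethoxy)-4-(3-methylbut-2-en-1-yl)phenoxy]silane, via aryllithium 7 (not isolated)
Conditions: n-BuLi, THF, 0 °C; then CuI (10 mol%), prenyl bromide, −78 °C to rt
Reagents that add atoms: prenyl bromide 6, CC(C)=CCBr
Why: Directed ortho-metalation occurs at the carbon between OMOM and OMe, the only site held by two coordinating groups and not shielded by the silyl ether, and the aryl metal is alkylated at the primary carbon of prenyl bromide (copper-catalysed SN2 allylation).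

**Step 4**
Reactants: 8 triisopropyl[3-methoxy-5-(methoxymethoxy)-4-(3-methylbut-2-en-1-yl)phenoxy]silane
Product: 9 3-methoxy-2-(3-methylbut-2-en-1-yl)-5-[(triisopropylsilyl)oxy]phenol
Conditions: HCl (3 M aq., cat.), MeOH, 40 °C
Reagents that add atoms: none
Why: Acid-catalysed acetal exchange with methanol (acetal cleavage) should free the O1 phenol while the aryl triisopropylsilyl ether and the trisubstituted alkene tolerate dilute acid at mild temperature.

**Step 5**
Reactants: 10 2,4-dihydroxybenzaldehyde; 11 tert-butyldimethylsilyl chloride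
Product: 12 2,4-bis[(tert-butyldimethylsilyl)oxy]benzaldehyde
Conditions: TBSCl (2.4 equiv), imidazole, DMF, rt
Reagents that add atoms: tert-butyldimethylsilyl chloride 11, CC(C)(C)[Si](C)(C)Cl
Why: Silyl ether formation at both phenols, chosen so that all three silyl groups of the later flavan fall in one near-neutral fluoride step.

**Step 6**
Reactants: 12 2,4-bis[(tert-butyldimethylsilyl)oxy]benzaldehyde; 13 vinylmagnesium bromide
Product: 14 rac-1-{2,4-bis[(tert-butyldimethylsilyl)oxy]phenyl}prop-2-en-1-ol
Conditions: vinylmagnesium bromide, THF, −78 °C; then H2O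
Reagents that add atoms: vinylmagnesium bromide 13, C=C[Mg]Br
Why: Grignard 1,2-addition to the aldehyde at low temperature, which should keep the ortho silyl group from migrating to the magnesium alkoxide; the new centre is racemic and is removed in step 7.

**Step 7**
Reactants: 14 rac-1-{2,4-bis[(tert-butyldimethylsilyl)oxy]phenyl}prop-2-en-1-ol
Product: 15 1-{2,4-bis[(tert-butyldimethylsilyl)oxy]phenyl}prop-2-en-1-one
Conditions: MnO2 (excess), CH2Cl2, rt; used at once
Reagents that add atoms: none
Why: Oxidation of an allylic and benzylic alcohol with manganese dioxide should give the aryl vinyl ketone without touching the silyl ethers, and immediate use avoids polymerisation of the enone.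

**Step 8**
Reactants: 9 3-methoxy-2-(3-methylbut-2-en-1-yl)-5-[(triisopropylsilyl)oxy]phenol; 15 1-{2,4-bis[(tert-butyldimethylsilyl)oxy]phenyl}prop-2-en-1-one; 16 diethyl 2,6-dimethyl-1,4-dihydropyridine-3,5-dicarboxylate (Hantzsch ester)
Product: 20 (2S)-2-{2,4-bis[(tert-butyldimethylsilyl)oxy]phenyl}-7-methoxy-8-(3-methylbut-2-en-1-yl)-5-[(triisopropylsilyl)oxy]chroman, via ketone 17 (not isolated), via hemiketal 18 (not isolated), via oxocarbenium ion 19 (not isolated)
Conditions: (R)-TRIP [(R)-3,3′-bis(2,4,6-triisopropylphenyl)-1,1′-binaphthyl-2,2′-diyl hydrogen phosphate] (10 mol%), 4 Å MS, toluene, 40 °C; then 16 (1.5 equiv), 0 °C to rt, one pot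
Reagents that add atoms: none
Why: Proposed new method: the phosphoric acid binds the O1–H of 9 and the carbonyl of 15 and delivers the enone β-carbon to C4a (Friedel–Crafts conjugate addition, C4–C4a), ketone 17 closes through O1 to hemiketal 18 (O1–C2), and acid-promoted loss of water gives oxocarbenium ion 19 as its chiral phosphate ion pair, which takes up hydride from 16 irreversibly. The closest known reaction types are the Brønsted acid-catalysed Friedel–Crafts addition and cyclisation of electron-rich phenols with enones to 2-aryl-chroman-2-ols, and the chiral phosphoric acid and Hantzsch ester transfer hydrogenation of isobenzopyrylium ions and of ortho-quinone methide-type cations; their merger into a reductive [3+3] annulation that gives a flavan is the new element. Ring C closes by 6-exo-trig attack of O1 on the ketone carbonyl. C2 is set by the catalyst alone: the phosphate, hydrogen-bonded to the N–H of the dihydropyridine, should shield one face of the planar cation so that hydride adds to the Re face of C2 and gives (S). The step needs C4a over C6 attack and C- over O-alkylation, secured by the ortho-directing hydrogen bond to O1–H, by the silyl group on the C5 oxygen (only O1 can close the ring, and C6 sits between OMe and the silyl ether) and by the reversibility of O-addition; it also needs hydride transfer to the cation only, secured by adding 16 after 15 is consumed, since neither ketone 17 nor the prenyl alkene accepts hydride from a dihydropyridine.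

**Step 9**
Reactants: 20 (2S)-2-{2,4-bis[(tert-butyldimethylsilyl)oxy]phenyl}-7-methoxy-8-(3-methylbut-2-en-1-yl)-5-[(triisopropylsilyl)oxy]chroman
Product: 21 4-[(2S)-5-hydroxy-7-methoxy-8-(3-methylbut-2-en-1-yl)-3,4-dihydro-2H-chromen-2-yl]benzene-1,3-diol (CNP0115018.1)
Conditions: TBAF (3.5 equiv), AcOH (3.5 equiv), THF, 0 °C
Reagents that add atoms: none
Why: Fluoride-mediated cleavage of the three aryl silyl ethers (desilylation), buffered with acetic acid so that no free phenoxide should open ring C through a quinone methide and erode C2.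

**Compound list**

1 | 5-methoxybenzene-1,3-diol (5-methoxyresorcinol) | COc1cc(O)cc(O)c1 | starting material
2 | triisopropylsilyl chloride | CC(C)[Si](Cl)(C(C)C)C(C)C | starting material
3 | 3-methoxy-5-[(triisopropylsilyl)oxy]phenol | COc1cc(O)cc(O[Si](C(C)C)(C(C)C)C(C)C)c1 | intermediate
4 | chloromethyl methyl ether | COCCl | starting material
5 | triisopropyl[3-methoxy-5-(methoxymethoxy)phenoxy]silane | COCOc1cc(OC)cc(O[Si](C(C)C)(C(C)C)C(C)C)c1 | intermediate
6 | 1-bromo-3-methylbut-2-ene (prenyl bromide) | CC(C)=CCBr | starting material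
7 | {2-methoxy-6-(methoxymethoxy)-4-[(triisopropylsilyl)oxy]phenyl}lithium | [Li]c1c(OCOC)cc(O[Si](C(C)C)(C(C)C)C(C)C)cc1OC | intermediate
8 | triisopropyl[3-methoxy-5-(methoxymethoxy)-4-(3-methylbut-2-en-1-yl)phenoxy]silane | COCOc1cc(O[Si](C(C)C)(C(C)C)C(C)C)cc(OC)c1CC=C(C)C | intermediate
9 | 3-methoxy-2-(3-methylbut-2-en-1-yl)-5-[(triisopropylsilyl)oxy]phenol | COc1cc(O[Si](C(C)C)(C(C)C)C(C)C)cc(O)c1CC=C(C)C | intermediate
10 | 2,4-dihydroxybenzaldehyde | O=Cc1ccc(O)cc1O | starting material
11 | tert-butyldimethylsilyl chloride | CC(C)(C)[Si](C)(C)Cl | starting material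
12 | 2,4-bis[(tert-butyldimethylsilyl)oxy]benzaldehyde | O=Cc1ccc(O[Si](C)(C)C(C)(C)C)cc1O[Si](C)(C)C(C)(C)C | intermediate
13 | vinylmagnesium bromide | C=C[Mg]Br | starting material
14 | rac-1-{2,4-bis[(tert-butyldimethylsilyl)oxy]phenyl}prop-2-en-1-ol | C=CC(O)c1ccc(O[Si](C)(C)C(C)(C)C)cc1O[Si](C)(C)C(C)(C)C | intermediate
15 | 1-{2,4-bis[(tert-butyldimethylsilyl)oxy]phenyl}prop-2-en-1-one | C=CC(=O)c1ccc(O[Si](C)(C)C(C)(C)C)cc1O[Si](C)(C)C(C)(C)C | intermediate
16 | diethyl 2,6-dimethyl-1,4-dihydropyridine-3,5-dicarboxylate (Hantzsch ester) | CCOC(=O)C1=C(C)NC(C)=C(C(=O)OCC)C1 | starting material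
17 | 1-{2,4-bis[(tert-butyldimethylsilyl)oxy]phenyl}-3-{2-hydroxy-4-methoxy-3-(3-methylbut-2-en-1-yl)-6-[(triisopropylsilyl)oxy]phenyl}propan-1-one | COc1cc(O[Si](C(C)C)(C(C)C)C(C)C)c(CCC(=O)c2ccc(O[Si](C)(C)C(C)(C)C)cc2O[Si](C)(C)C(C)(C)C)c(O)c1CC=C(C)C | intermediate
18 | rac-2-{2,4-bis[(tert-butyldimethylsilyl)oxy]phenyl}-7-methoxy-8-(3-methylbut-2-en-1-yl)-5-[(triisopropylsilyl)oxy]chroman-2-ol | COc1cc(O[Si](C(C)C)(C(C)C)C(C)C)c2c(c1CC=C(C)C)OC(O)(c1ccc(O[Si](C)(C)C(C)(C)C)cc1O[Si](C)(C)C(C)(C)C)CC2 | intermediate
19 | 2-{2,4-bis[(tert-butyldimethylsilyl)oxy]phenyl}-7-methoxy-8-(3-methylbut-2-en-1-yl)-5-[(triisopropylsilyl)oxy]-3,4-dihydrochromenylium ion (as its chiral phosphate ion pair) | COc1cc(O[Si](C(C)C)(C(C)C)C(C)C)c2c(c1CC=C(C)C)[O+]=C(c1ccc(O[Si](C)(C)C(C)(C)C)cc1O[Si](C)(C)C(C)(C)C)CC2 | intermediate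
20 | (2S)-2-{2,4-bis[(tert-butyldimethylsilyl)oxy]phenyl}-7-methoxy-8-(3-methylbut-2-en-1-yl)-5-[(triisopropylsilyl)oxy]chroman | COc1cc(O[Si](C(C)C)(C(C)C)C(C)C)c2c(c1CC=C(C)C)O[C@H](c1ccc(O[Si](C)(C)C(C)(C)C)cc1O[Si](C)(C)C(C)(C)C)CC2 | intermediate
21 | 4-[(2S)-5-hydroxy-7-methoxy-8-(3-methylbut-2-en-1-yl)-3,4-dihydro-2H-chromen-2-yl]benzene-1,3-diol | COc1cc(O)c2c(c1CC=C(C)C)O[C@H](c1ccc(O)cc1O)CC2 | target

**Step count.** Total: 9 steps. Longest linear sequence: 6 steps (1, 2, 3, 4, 8, 9).

**Steps most likely to fail**

Step 8 (proposed new method). The ion pair between cation 19 and the phosphate may be too loose for good facial selectivity in the hydride transfer, ionisation of hemiketal 18 may be slow, and attack at C6 (para to O1–H) may compete. The fallback uses known chemistry and sets out from 9 and 15. Friedel–Crafts conjugate addition under an achiral acid (diphenyl phosphate, toluene, 40 °C) should give ketone 17, which is isolated. Noyori asymmetric transfer hydrogenation of the aryl ketone with RuCl[(R,R)-TsDPEN](p-cymene) in HCO2H/Et3N should give (1R)-1-{2,4-bis[(tert-butyldimethylsilyl)oxy]phenyl}-3-{2-hydroxy-4-methoxy-3-(3-methylbut-2-en-1-yl)-6-[(triisopropylsilyl)oxy]phenyl}propan-1-ol F1. Intramolecular Mitsunobu etherification (PPh3, DIAD, THF, 0 °C) then closes O1–C2 with inversion, so the (R)-alcohol becomes the (S)-flavan. The fallback comes back to the route at 20.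

Step 4. The freed ortho-prenylphenol may cyclise onto its alkene under acid (dimethylchroman formation), or the silyl ether may be partly lost during acetal cleavage. The fallback avoids the acetal altogether and sets out from 3. Ortho-C-prenylation of the sodium phenoxide in a non-polar solvent (NaH, toluene, rt, then prenyl bromide 6) should alkylate the ortho carbon between the phenoxide and OMe, because the other ortho carbon and the para carbon are shielded by the silyl ether. This gives 9 directly, where the fallback comes back to the route; it makes no new compound (F0).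

Step 9. A transient 4′-phenoxide may open ring C through a para-quinone methide with loss of configuration at C2, and the hindered triisopropylsilyl ether may be cleaved incompletely. The fallback sets out from 20 and exchanges silyl for acetyl in one pot (TBAF, Ac2O, THF, 0 °C), so each phenoxide is acetylated as it forms. This should give (2S)-5-acetoxy-2-(2,4-diacetoxyphenyl)-7-methoxy-8-(3-methylbut-2-en-1-yl)chroman F2, which can be purified. Neutral deacetylation of the aryl acetates (NH4OAc, aqueous MeOH, rt) then comes back to the route at 21.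

**Further compounds**

F1 | step 8 | (1R)-1-{2,4-bis[(tert-butyldimethylsilyl)oxy]phenyl}-3-{2-hydroxy-4-methoxy-3-(3-methylbut-2-en-1-yl)-6-[(triisopropylsilyl)oxy]phenyl}propan-1-ol | COc1cc(O[Si](C(C)C)(C(C)C)C(C)C)c(CC[C@@H](O)c2ccc(O[Si](C)(C)C(C)(C)C)cc2O[Si](C)(C)C(C)(C)C)c(O)c1CC=C(C)C
F2 | step 9 | (2S)-5-acetoxy-2-(2,4-diacetoxyphenyl)-7-methoxy-8-(3-methylbut-2-en-1-yl)chroman | COc1cc(OC(C)=O)c2c(c1CC=C(C)C)O[C@H](c1ccc(OC(C)=O)cc1OC(C)=O)CC2
F0 | step 4 | none | none
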